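We begin with the easy step, counting moles: the two substrates together come to 0.138 M, which is more than the 0.0759 M of coupling partner, so if each substrate takes one partner, the asked flask holds too little partner to serve both in full.

the same everywhere: starting material 0.069 M; coupling partner 0.0759 M; protic impurity 1.38 mM; free catalyst 0.22 mM
- alpha: second substrate 0.069 M; temperature 20 °C; the very flask that is asked about, followed so far
- theta: second substrate 0.069 M; temperature 26 °C; run made earlier
- flask: second substrate 0.0690 M; temperature 20 °C; time 1.0 h

| run | time / min | target / % | starting material / % |
|---|---|---|---|
| alpha | 3.00 | 13 | 85 |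
| alpha | 10.0 | 31 | 68 |
| alpha | 15.0 | 38 | 62 |
| alpha | 25.0 | 46 | 51 |
| alpha | 40.0 | 51 | 49 |
| alpha | 50.0 | 51 | 48 |
| theta | 3.00 | 16 | 83 |
| theta | 10.0 | 37 | 61 |
| theta | 15.0 | 43 | 55 |
| theta | 25.0 | 52 | 50 |
| theta | 40.0 | 48 | 51 |
| theta | 50.0 | 48 | 50 |

(standard deviation of a reading: 1.5 percentage points)

- target that was removed still counts
- the numbers in the tables scatter with a standard deviation of 1.5 percentage points
- additions bring no volume worth counting

- winter: at 1.0 h add coupling partner, 50.0% of the amount charged, then wait 2.0 h
- midnight: at 1.0 h raise the temperature by 10 K, then wait 2.0 h
- spring: at 1.0 h add free catalyst, 100% of the amount charged, then wait 2.0 h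
- dusk: change nothing and wait 2.0 h more
- noon: at 1.0 h take out 90% of the target then present, then wait 2.0 h

* target, in percent of the starting material first charged, at 1.0 h
* the remedy with the largest gain of target, or "none" below 2 percentage points (winter / midnight / spring / dusk / noon / none)
* target present, with what was taken out counted in, in percent of the starting material first charged, after winter
* target present, with what was taken out counted in, in percent of the starting material first charged, after midnight

Now the alpha run, which is this flask followed so far, in slow motion. In the first instants, at 3.00 min, target reads 13%, already 40.8 times the free catalyst charged, so the catalyst turns over and is no reagent. In the middle the alpha run slows: from 15.0 min to 25.0 min target gains 8 percentage points, less than in the first 3.00 min, while starting material still reads 51%. At the end target reads 51% and then 51%, with 48% of starting material beside it. The theta run, at 26 °C, reads 37% at 10.0 min against 31% in the alpha run, so warmth hurries it, yet its last reading is no higher.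

So we read the end of the alpha run as partner shared between two substrates. Target stands at 0.0352 M, a share of 0.464 of the partner charged. We carry the selectivity factor, how readily the second substrate takes partner relative to starting material, with target's share of the partner used equal to [starting material]/([starting material] + factor × [second substrate]), both concentrations as charged. The equal charges give it as 1.16, a reading with the scatter in it. Our reckoning then commits to 51% at the hour, and to the same after heat, which brings no partner. The added partner, split by that share, gives 76.5%.

The forecast says 51% at the hour, names winter as the remedy, and gives 78% after it, above our figure, and 51% after heat. Its ground: “a temperature-independent plateau favours a stoichiometric limit”.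

The flask gives 50.4% at the hour. The best remedy is winter, which gains 27 points and reaches 77.8%. Heat leaves 50.4%, a gain of 0.037 points, under the margin of 2 points. The forecast stands.

    starting material + free catalyst ⇌ catalyst intermediate A (K = 40.6 L mol⁻¹, k = 7.65 L mol⁻¹ s⁻¹, Ea = 38.0 kJ mol⁻¹, ΔH = −24.0 kJ mol⁻¹)
    coupling partner + catalyst intermediate A → free catalyst + target (k = 10.8 L mol⁻¹ s⁻¹, Ea = 54.0 kJ mol⁻¹)
    second substrate + free catalyst ⇌ catalyst intermediate B (K = 41.0 L mol⁻¹, k = 8.04 L mol⁻¹ s⁻¹, Ea = 48.0 kJ mol⁻¹, ΔH = −10.0 kJ mol⁻¹)
    coupling partner + catalyst intermediate B → free catalyst + second product (k = 17.7 L mol⁻¹ s⁻¹, Ea = 53.0 kJ mol⁻¹)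
    starting material + protic impurity → quenched substrate (k = 1.17 L mol⁻¹ s⁻¹, Ea = 60.0 kJ mol⁻¹)
    (constants at 20 °C)

At 60.0 min the flask has 0.0887% of its partner left, so partner is the limiting reagent, and winter's gain owes a part of its size to the loss of second substrate and free catalyst to catalyst intermediate B: in the run with that step taken away, winter gains 6.2 points against 27 points. Our factor puts 0.0407 M into second product, and the flask holds 0.0411 M. With 0.28 M of second substrate, the factor gives 19.3% of target; that neighbour gives 18.4%.

(The numbers in the tables stem from a simulated flask with constants of no real substance; the scatter is artificial.)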